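**Retrosynthetic overview**

- The target is the 3',3'''-linked dimer of 7,4'-dihydroxyisoflavone; the last disconnection is the pair of ring B methyl ethers (4'-OMe, 4'''-OMe).
- Key disconnection: both rings A (C4a, C5, C6, C7, C8, C8a) are removed by a double retro-[4+2] across C4a–C5 and C8–C8a. The feature used is that each ring A carries a single oxygen, at C7, meta to the O1-bearing C8a and para to C4a. That is where the silyloxy carbon of 1-methoxy-3-silyloxybutadiene lands when its CH2 end bonds to the pyranone carbon next to O1.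
- This leads back to a bis(3-aryl-5-phenylsulfinyl-4-pyranone). Its two pyranone rings (rings C) come from a bis(β-keto sulfoxide) by double aminomethylenation and acid closure.
- The bis(β-keto sulfoxide) comes from a bis(arylacetate) and lithiated methyl phenyl sulfoxide. The C3'–C3''' biaryl bond is made first, by reductive homocoupling of methyl (3-bromo-4-methoxyphenyl)acetate.
- Ring order: rings B (purchased) → biaryl bond → rings C → rings A (key step) → O-demethylation.

Key step: step 5

Assumption: methyl phenyl sulfoxide is used as the racemate, so 6, 7, 8, 10 and 11 (and F5, F6) are mixtures of diastereomers at sulfur and, for 10 and 11, at carbon. One isomer is drawn in each SMILES, enamine geometries are left open, and all isomers converge because every one of these stereocentres is removed in step 5.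

**Route**

Step 1
Reactants: 1 (3-bromo-4-methoxyphenyl)acetic acid
Product: 2 methyl (3-bromo-4-methoxyphenyl)acetate
Conditions: MeOH, H2SO4 (cat.), reflux
Reagents that add atoms: methanol, CO
Why: Acid-catalysed Fischer esterification in excess methanol should convert the acid cleanly, the aryl bromide and methyl ether being inert to these conditions.

Step 2
Reactants: 2 methyl (3-bromo-4-methoxyphenyl)acetate (two molecules)
Product: 3 dimethyl 2,2'-(6,6'-dimethoxybiphenyl-3,3'-diyl)diacetate
Conditions: NiBr2(PPh3)2 (10 mol %), Zn dust, Et4NI, THF, 50 °C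
Reagents that add atoms: none
Why: Nickel-catalysed reductive homocoupling (Ullmann-type): Zn reduces the nickel dibromide complex to zerovalent nickel, which inserts into the C–Br bond and joins two aryl groups at the carbon ortho to the methoxy group, and the neutral medium leaves the esters and their acidic CH2 groups untouched.

Step 3
Reactants: 3 dimethyl 2,2'-(6,6'-dimethoxybiphenyl-3,3'-diyl)diacetate; 4 methyl phenyl sulfoxide (racemic)
Product: 6 1,1'-(6,6'-dimethoxybiphenyl-3,3'-diyl)bis[3-(phenylsulfinyl)propan-2-one], via (phenylsulfinyl)methyllithium 5 (not isolated)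
Conditions: 4 (5 equiv), LDA (5 equiv, commercial solution), THF, −78 °C; then 3, −78 → 0 °C; cold 1 M HCl quench
Reagents that add atoms: none
Why: Claisen-type acylation of an α-sulfinyl carbanion by an ester: 5 adds to each ester carbonyl, methoxide leaves, and the β-keto sulfoxide is deprotonated by a second equivalent of 5 as it forms, which shields it from further addition; the sulfur configuration is not controlled and does not need to be.

Step 4
Reactants: 6 1,1'-(6,6'-dimethoxybiphenyl-3,3'-diyl)bis[3-(phenylsulfinyl)propan-2-one]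
Product: 8 3,3'-(6,6'-dimethoxybiphenyl-3,3'-diyl)bis[5-(phenylsulfinyl)-4H-pyran-4-one], via bis(dimethylamino)pentadienone 7 (not isolated)
Conditions: Me2NCH(OMe)2 (10 equiv), toluene, 90 °C; evaporate; then 1 M H2SO4, THF, 40 °C
Reagents that add atoms: N,N-dimethylformamide dimethyl acetal, COC(OC)N(C)C; water, O
Why: Double aminomethylenation with the amide acetal, first at the sulfinyl-activated and then at the benzylic α-carbon, should give 7, and aqueous acid hydrolyses one enamine end to an enol that adds to the other and expels dimethylamine (the usual 4-pyranone synthesis from 1,3-disubstituted acetones), a halide-free acid being chosen to spare the sulfoxide.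

Step 5
Reactants: 8 3,3'-(6,6'-dimethoxybiphenyl-3,3'-diyl)bis[5-(phenylsulfinyl)-4H-pyran-4-one]; 9 (E)-1-methoxy-3-(trimethylsilyloxy)buta-1,3-diene (two molecules react, used in excess)
Product: 12 3,3'-(6,6'-dimethoxybiphenyl-3,3'-diyl)bis(7-hydroxy-4H-chromen-4-one), via bis-cycloadduct 10 (not isolated), via bis-dihydrochromone 11 (not isolated)
Conditions: 9 (8 equiv), toluene, 100 °C, sealed tube; then 1 M HCl, THF, rt
Reagents that add atoms: none
Why: Proposed new method: the silyloxydiene should add to the push–pull C5=C6 bond of each pyranone in a polarised, asynchronous [4+2] process, its CH2 terminus bonding first to C6 (the carbon on O1, β to both C4=O and S=O) and its methoxy-bearing terminus then closing onto the sulfinyl carbon C5, which gives the cis-fused adduct 10 with the silyloxy carbon at the future C7. The closest known reaction type is the Diels–Alder reaction of sulfinyl-activated quinones, cyclic enones and acceptor-substituted chromones with 1-oxygenated dienes followed by sulfoxide syn-elimination; a 3-aryl-5-sulfinyl-4-pyranone has not been used in this way. Each ring A is closed by the intermolecular cycloaddition itself, which forms C8–C8a and C4a–C5 (six-membered carbocycle, [4+2] mode). The stereocentres created at C4a, C5 and C8a are transient: the cis fusion holds the sulfinyl group and H8a syn, so thermal Ei loss of PhSOH regenerates the C4a=C8a vinylogous ester (11), and acid then ionises the doubly allylic 5-methoxy group and cleaves the silyl ether, so both rings aromatise and no stereocentre remains. The step needs site selectivity for C5=C6 over the aryl-bearing C2=C3 (secured by the second acceptor and the lower hindrance at C5=C6), the head-to-tail orientation (secured by the electrophilicity of C6 and the nucleophilic CH2 end of the diene), and elimination towards H8a and not H5 (favoured because it restores the pyranone conjugation). Acid is withheld until sulfoxide loss is complete, so that a C7 ketone cannot open the O1–C8a bond by retro-oxa-Michael reaction.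

Step 6
Reactants: 12 3,3'-(6,6'-dimethoxybiphenyl-3,3'-diyl)bis(7-hydroxy-4H-chromen-4-one)
Product: 13 3,3'-(6,6'-dihydroxybiphenyl-3,3'-diyl)bis(7-hydroxy-4H-chromen-4-one) (target, CNP0386002.0)
Conditions: BBr3 (8 equiv), CH2Cl2, −78 °C → rt; then H2O
Reagents that add atoms: none
Why: Lewis-acid ether cleavage with BBr3 (O-demethylation through the aryloxydibromoborane and MeBr) is routine for 4'-methoxyisoflavones and 2,2'-dimethoxybiaryls, and the pyranone carbonyls and free 7-hydroxy groups only bind extra reagent, which the excess allows for.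

**Compound list**

1 | (3-bromo-4-methoxyphenyl)acetic acid | OC(=O)Cc1ccc(OC)c(Br)c1 | starting material
2 | methyl (3-bromo-4-methoxyphenyl)acetate | COC(=O)Cc1ccc(OC)c(Br)c1 | intermediate
3 | dimethyl 2,2'-(6,6'-dimethoxybiphenyl-3,3'-diyl)diacetate | COC(=O)Cc1ccc(OC)c(-c2cc(CC(=O)OC)ccc2OC)c1 | intermediate
4 | methyl phenyl sulfoxide (racemic) | CS(=O)c1ccccc1 | starting material
5 | (phenylsulfinyl)methyllithium (racemic, not isolated) | [Li]CS(=O)c1ccccc1 | intermediate
6 | 1,1'-(6,6'-dimethoxybiphenyl-3,3'-diyl)bis[3-(phenylsulfinyl)propan-2-one] (sulfur diastereomer mixture, one drawn) | COc1ccc(CC(=O)C[S@](=O)c2ccccc2)cc1-c1cc(CC(=O)C[S@](=O)c2ccccc2)ccc1OC | intermediate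
7 | 2,2'-(6,6'-dimethoxybiphenyl-3,3'-diyl)bis[1,5-bis(dimethylamino)-4-(phenylsulfinyl)penta-1,4-dien-3-one] (not isolated; enamine geometry not fixed, one sulfur configuration drawn) | COc1ccc(C(=CN(C)C)C(=O)C(=CN(C)C)[S@](=O)c2ccccc2)cc1-c1cc(C(=CN(C)C)C(=O)C(=CN(C)C)[S@](=O)c2ccccc2)ccc1OC | intermediate
8 | 3,3'-(6,6'-dimethoxybiphenyl-3,3'-diyl)bis[5-(phenylsulfinyl)-4H-pyran-4-one] (sulfur diastereomer mixture, one drawn) | O=c1c([S@](=O)c2ccccc2)cocc1-c1ccc(OC)c(-c2cc(-c3cocc([S@](=O)c4ccccc4)c3=O)ccc2OC)c1 | intermediate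
9 | (E)-1-methoxy-3-(trimethylsilyloxy)buta-1,3-diene | CO/C=C/C(=C)O[Si](C)(C)C | starting material
10 | 3,3'-(6,6'-dimethoxybiphenyl-3,3'-diyl)bis[5-methoxy-4a-(phenylsulfinyl)-7-(trimethylsilyloxy)-4a,5,8,8a-tetrahydro-4H-chromen-4-one] (not isolated; cis-fused, sulfinyl and H8a syn, 5-OMe anti to sulfinyl; one diastereomer drawn) | COc1ccc(C2=CO[C@H]3CC(O[Si](C)(C)C)=C[C@@H](OC)[C@]3(C2=O)[S@](=O)c2ccccc2)cc1-c1cc(C2=CO[C@H]3CC(O[Si](C)(C)C)=C[C@@H](OC)[C@]3(C2=O)[S@](=O)c2ccccc2)ccc1OC | intermediate
11 | 3,3'-(6,6'-dimethoxybiphenyl-3,3'-diyl)bis[5-methoxy-7-(trimethylsilyloxy)-5,8-dihydro-4H-chromen-4-one] (not isolated; one C5 configuration drawn) | COc1ccc(C2=COC3=C(C2=O)[C@H](OC)C=C(O[Si](C)(C)C)C3)cc1-c1cc(C2=COC3=C(C2=O)[C@H](OC)C=C(O[Si](C)(C)C)C3)ccc1OC | intermediate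
12 | 3,3'-(6,6'-dimethoxybiphenyl-3,3'-diyl)bis(7-hydroxy-4H-chromen-4-one) (4',4'''-di-O-methyl ether of the target) | O=c1c(-c2ccc(OC)c(-c3cc(-c4coc5cc(O)ccc5c4=O)ccc3OC)c2)coc2cc(O)ccc12 | intermediate
13 | 3,3'-(6,6'-dihydroxybiphenyl-3,3'-diyl)bis(7-hydroxy-4H-chromen-4-one) | O=c1c(-c2ccc(O)c(-c3cc(-c4coc5cc(O)ccc5c4=O)ccc3O)c2)coc2cc(O)ccc12 | target

**Step count and risk**

Total step count: 6. Longest linear sequence: 6 steps (1 → 2 → 3 → 6 → 8 → 12 → 13).

Steps most likely to fail:

1. Step 5. Three processes could defeat it. The vinylogous-ester C5=C6 bond may be too weak a dienophile, so that the diene is consumed by the liberated sulfenic acid before it adds. The syn-elimination may run towards H5 instead of H8a, giving a cross-conjugated dienol ether that cannot aromatise by methanol loss. The pyranone O1–C8a bond may open if a C7 ketone is unmasked before sulfur has left. The fallback, known chemistry throughout, builds rings A from resorcinol instead; it sets out from 3 and returns at 12. Saponification of 3 (LiOH, THF–H2O, rt) should give 2,2'-(6,6'-dimethoxybiphenyl-3,3'-diyl)diacetic acid F1. Friedel–Crafts acylation of resorcinol (2.2 equiv) with F1 in BF3·OEt2 at 85 °C should give the bis-deoxybenzoin 2,2'-(6,6'-dimethoxybiphenyl-3,3'-diyl)bis[1-(2,4-dihydroxyphenyl)ethan-1-one] F2. Treatment of F2 with DMF, BF3·OEt2 and MsCl at 60 °C inserts C2 and closes both pyranone rings onto the 2-hydroxy groups, giving 12.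

2. Step 3. Proton transfer from the benzylic ester CH2 to the strongly basic sulfinyl carbanion may outrun addition to the carbonyl, so that the ester is only enolised and returns on quench. The fallback turns that acidity to use; it sets out from 3 and returns at 6. Deprotonation of 3 with LiHMDS (2.1 equiv per ester, THF, −78 °C) and C-acylation with (phenylsulfanyl)acetyl chloride (crossed Claisen) should give dimethyl 2,2'-(6,6'-dimethoxybiphenyl-3,3'-diyl)bis[3-oxo-4-(phenylsulfanyl)butanoate] F3. Krapcho dealkoxycarbonylation (LiCl, wet DMSO, 130 °C) should give 1,1'-(6,6'-dimethoxybiphenyl-3,3'-diyl)bis[3-(phenylsulfanyl)propan-2-one] F4. Oxidation of F4 with NaIO4 (MeOH–H2O, 0 °C) stops at the sulfoxide and gives 6.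

3. Step 4. After the first condensation the ketone is a vinylogous amide, and the second aminomethylenation at the benzylic carbon may stall, leaving a mono-enaminone that cannot close. The fallback introduces the second one-carbon unit by enolate formylation; it sets out from 6 and returns at 8. Me2NCH(OMe)2 (2.2 equiv, CH2Cl2, rt) should react only at the sulfinyl-activated carbon to give 1,1'-(6,6'-dimethoxybiphenyl-3,3'-diyl)bis[4-(dimethylamino)-3-(phenylsulfinyl)but-3-en-2-one] F5. Deprotonation of F5 at the benzylic carbon (LiHMDS, THF, −78 °C) and Claisen formylation with ethyl formate should give 2,2'-(6,6'-dimethoxybiphenyl-3,3'-diyl)bis[5-(dimethylamino)-1-hydroxy-4-(phenylsulfinyl)penta-1,4-dien-3-one] F6. On treatment with TFA in CH2Cl2 the enol oxygen of F6 adds to the enaminone terminus and dimethylamine is lost, giving 8.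

**Further compounds**

F1 | step 5 | 2,2'-(6,6'-dimethoxybiphenyl-3,3'-diyl)diacetic acid | OC(=O)Cc1ccc(OC)c(-c2cc(CC(=O)O)ccc2OC)c1
F2 | step 5 | 2,2'-(6,6'-dimethoxybiphenyl-3,3'-diyl)bis[1-(2,4-dihydroxyphenyl)ethan-1-one] | COc1ccc(CC(=O)c2ccc(O)cc2O)cc1-c1cc(CC(=O)c2ccc(O)cc2O)ccc1OC
F3 | step 3 | dimethyl 2,2'-(6,6'-dimethoxybiphenyl-3,3'-diyl)bis[3-oxo-4-(phenylsulfanyl)butanoate] | COc1ccc(C(C(=O)OC)C(=O)CSc2ccccc2)cc1-c1cc(C(C(=O)OC)C(=O)CSc2ccccc2)ccc1OC
F4 | step 3 | 1,1'-(6,6'-dimethoxybiphenyl-3,3'-diyl)bis[3-(phenylsulfanyl)propan-2-one] | COc1ccc(CC(=O)CSc2ccccc2)cc1-c1cc(CC(=O)CSc2ccccc2)ccc1OC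
F5 | step 4 | 1,1'-(6,6'-dimethoxybiphenyl-3,3'-diyl)bis[4-(dimethylamino)-3-(phenylsulfinyl)but-3-en-2-one] | COc1ccc(CC(=O)C(=CN(C)C)[S@](=O)c2ccccc2)cc1-c1cc(CC(=O)C(=CN(C)C)[S@](=O)c2ccccc2)ccc1OC
F6 | step 4 | 2,2'-(6,6'-dimethoxybiphenyl-3,3'-diyl)bis[5-(dimethylamino)-1-hydroxy-4-(phenylsulfinyl)penta-1,4-dien-3-one] | COc1ccc(C(=CO)C(=O)C(=CN(C)C)[S@](=O)c2ccccc2)cc1-c1cc(C(=CO)C(=O)C(=CN(C)C)[S@](=O)c2ccccc2)ccc1OC
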